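**Strategy.** The target is a 20-membered meta,para-cyclophane: a resorcinol ring A and a pyrogallol ring B joined by one ether oxygen and by a twelve-carbon chain (C1′ on ring A to C12′ on ring B) that carries no substituent and no stereocentre. Everything rests on cutting C9′–C10′, a bond flanked only by methylene groups and far from both arenes. It is closed as an alkene by ring-closing metathesis, and the same ruthenium charge saturates it under hydrogen. The precursor is an acyclic diaryl ether with a dec-9-enyl chain on ring A and a but-3-enyl chain on ring B, assembled by one Ullmann and two Negishi couplings; the methyl ethers are cleaved last.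

Key step: step 4

Remark: C10′ is the third chain carbon counted from ring B. The target has no stereocentre; alkene 9 is an E/Z mixture whose geometry is erased in the same step. But-3-enylzinc bromide 2 is taken as the commercial THF solution.

**Step 1**
Reactants: 1 4-bromo-2,6-dimethoxyphenol; 2 but-3-en-1-ylzinc bromide
Product: 3 4-(but-3-en-1-yl)-2,6-dimethoxyphenol
Conditions: Pd(OAc)2 (2 mol%), SPhos (4 mol%), 2 (2.5 equiv, slow addition), THF, 25 to 50 °C
Reagents that add atoms: none
Why: Negishi cross-coupling, in which oxidative addition of Pd(0)/SPhos into the aryl C–Br bond, transmetalation from the primary alkylzinc and reductive elimination should outrun protonolysis of the C–Zn bond by the free phenol, which this catalyst system is known to tolerate.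

**Step 2**
Reactants: 3 4-(but-3-en-1-yl)-2,6-dimethoxyphenol; 4 1,3-dibromo-5-methoxybenzene (3 equiv)
Product: 5 5-(but-3-en-1-yl)-2-(3-bromo-5-methoxyphenoxy)-1,3-dimethoxybenzene
Conditions: CuI (10 mol%), picolinic acid (20 mol%), K3PO4 (2 equiv), DMSO, 90 °C, Ar
Reagents that add atoms: none
Why: Ullmann-type copper-catalysed C–O coupling with picolinic acid, a ligand suited to di-ortho-substituted phenols; the excess of symmetrical dibromide 4 and the deactivation of the second C–Br bond by the new aryloxy donor should hold the reaction at mono-arylation, and the terminal alkene is inert.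

**Step 3**
Reactants: 5 5-(but-3-en-1-yl)-2-(3-bromo-5-methoxyphenoxy)-1,3-dimethoxybenzene; 6 10-bromodec-1-ene
Product: 8 5-(but-3-en-1-yl)-2-[3-(dec-9-en-1-yl)-5-methoxyphenoxy]-1,3-dimethoxybenzene, via dec-9-en-1-ylzinc bromide 7 (not isolated)
Conditions: 6 (1.5 equiv), Zn dust (activated with BrCH2CH2Br/TMSCl), LiCl, THF, 50 °C; then 5, Pd(OAc)2 (2 mol%), SPhos (4 mol%), THF, 25 to 50 °C
Reagents that add atoms: none
Why: LiCl-assisted zinc insertion into the primary C–Br bond of 6 leaves the alkene untouched, and Negishi coupling of the resulting primary alkylzinc with the single aryl bromide of 5 should form the sp2–sp3 bond with reductive elimination faster than β-hydride elimination under SPhos.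

**Step 4**
Reactants: 8 5-(but-3-en-1-yl)-2-[3-(dec-9-en-1-yl)-5-methoxyphenoxy]-1,3-dimethoxybenzene
Product: 10 tri-O-methyl ether of the target (saturated 20-membered macrocycle), via macrocyclic alkene 9 (not isolated)
Conditions: Grubbs II (10 mol% in two portions), 1,2-dichloroethane (1 mM), 50 °C, Ar sparge; then H2 (50 bar), 70 °C
Reagents that add atoms: none
Why: The ruthenium benzylidene exchanges with one terminal vinyl group by [2+2] cycloaddition and cycloreversion, the new alkylidene captures the second vinyl group through a ruthenacyclobutane that collapses to the C9′=C10′ alkene 9 and ethylene, and under H2 the same ruthenium becomes a hydride that saturates this 1,2-disubstituted alkene. The closest known reaction type is macrocyclic ring-closing olefin metathesis run in tandem with in situ hydrogenation by the spent metathesis catalyst. One ring is closed, the 20-membered meta,para-bridged diaryl ether ring, by end-to-end closure of an α,ω-diene under high dilution with both chain termini lost as ethylene. No stereocentre is formed, and the E and Z isomers of 9 converge on one product on hydrogenation. The step needs ring closure to win over acyclic diene metathesis oligomerisation and over double-bond migration before closure: the first is served by 1 mM concentration, ethylene removal, a strain-free large ring and reversible backbiting of oligomers, the second by two unhindered monosubstituted olefins with no allylic heteroatom or chelating group. The aryl methyl ethers and the diaryl ether are inert to both the carbene and the hydride.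

**Step 5**
Reactants: 10 tri-O-methyl ether of the target
Product: 11 target CNP0314249.0
Conditions: BBr3 (6 equiv), CH2Cl2, −78 °C to rt; then H2O, 0 °C, under Ar
Reagents that add atoms: none
Why: BBr3 demethylation, in which boron coordinates each methoxy oxygen and bromide attacks the methyl carbon by SN2, whereas the diaryl ether offers no sp3 carbon and should survive; aqueous work-up hydrolyses the aryl borates to the three phenols.

**Compound list**
1 | 4-bromo-2,6-dimethoxyphenol | COc1cc(Br)cc(OC)c1O | starting material
2 | but-3-en-1-ylzinc bromide (THF solution) | C=CCC[Zn]Br | starting material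
3 | 4-(but-3-en-1-yl)-2,6-dimethoxyphenol | C=CCCc1cc(OC)c(O)c(OC)c1 | intermediate
4 | 1,3-dibromo-5-methoxybenzene (3,5-dibromoanisole) | COc1cc(Br)cc(Br)c1 | starting material
5 | 5-(but-3-en-1-yl)-2-(3-bromo-5-methoxyphenoxy)-1,3-dimethoxybenzene | C=CCCc1cc(OC)c(Oc2cc(Br)cc(OC)c2)c(OC)c1 | intermediate
6 | 10-bromodec-1-ene | C=CCCCCCCCCBr | starting material
7 | dec-9-en-1-ylzinc bromide | C=CCCCCCCCC[Zn]Br | intermediate (not isolated)
8 | 5-(but-3-en-1-yl)-2-[3-(dec-9-en-1-yl)-5-methoxyphenoxy]-1,3-dimethoxybenzene | C=CCCc1cc(OC)c(Oc2cc(OC)cc(CCCCCCCCC=C)c2)c(OC)c1 | intermediate
9 | macrocyclic alkene, E/Z mixture: the 20-membered ring of 10 with a C9′=C10′ double bond (third and fourth chain carbons from ring B) | COc1cc2cc(c1)Oc1c(OC)cc(cc1OC)CCC=CCCCCCCCC2 | intermediate (not isolated)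
10 | tri-O-methyl ether of the target: saturated 20-membered macrocycle, 5-methoxy-1,3-phenylene ring A, 2,6-dimethoxy-1,4-phenylene ring B (both OMe ortho to the ether oxygen), dodecamethylene bridge | COc1cc2cc(c1)Oc1c(OC)cc(cc1OC)CCCCCCCCCCCC2 | intermediate
11 | CNP0314249.0: the same macrocycle with three free OH groups (ring A 5-hydroxy; ring B 2,6-dihydroxy, both ortho to the ether oxygen) | Oc1cc2cc(c1)Oc1c(O)cc(cc1O)CCCCCCCCCCCC2 | target
12 | syringaldehyde (4-hydroxy-3,5-dimethoxybenzaldehyde), used only in the fallback to step 1 | COc1cc(C=O)cc(OC)c1O | starting material

**Total step count:** 5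
**Longest linear sequence:** 5 steps (1 → 3 → 5 → 8 → 10 → 11)

**Steps most likely to fail**

Step 4. Intermolecular metathesis may outpace ring closure and give oligomers. Double-bond migration before closure would give ring-contracted homologues, and the dilute ruthenium hydride may saturate the ring alkene incompletely. The fallback forms the same bond by reductive carbonyl coupling instead of metathesis and sets out from 8. Lemieux–Johnson cleavage of both vinyl groups (OsO4 cat., NaIO4, 2,6-lutidine, dioxane/H2O, rt) should give the dialdehyde 3-[4-[3-methoxy-5-(9-oxononyl)phenoxy]-3,5-dimethoxyphenyl]propanal F1. Intramolecular McMurry coupling (TiCl3(DME)1.5, Zn–Cu, DME, reflux, syringe-pump addition) should then close the C9′=C10′ alkene to give 9, here isolated. Hydrogenation (H2, Pd/C, EtOAc, rt) should give 10, where the route is rejoined.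

Step 2. C–O bond formation at the di-ortho-substituted phenoxide may be slow, both bromides of 4 may be arylated, and the electron-rich phenol may be oxidised at 90 °C. The fallback replaces the substitution of an aryl halide by an oxidative Chan–Lam–Evans coupling with a monofunctional aryl donor, which removes the desymmetrisation. It sets out from 3: 3-bromo-5-methoxyphenylboronic acid (COc1cc(Br)cc(c1)B(O)O), Cu(OAc)2, pyridine, 4 Å molecular sieves, CH2Cl2, air, rt should give 5 directly, where the route is rejoined. No compound outside the compound list is made (entry F0 below).

Step 1. Protonolysis of the alkylzinc by the free phenol may outrun transmetalation, oxidative addition into the electron-rich bromophenoxide may stall, and palladium hydride chain walking may move the terminal double bond. The fallback builds the side chain by carbonyl allylation and ionic deoxygenation instead of cross-coupling. It sets out from 12, which replaces 1 and 2. Allylmagnesium bromide (C=CC[Mg]Br, 2.2 equiv, THF, 0 °C) should give racemic 4-(1-hydroxybut-3-en-1-yl)-2,6-dimethoxyphenol F2. Et3SiH, TFA, CH2Cl2, −20 to 0 °C should then reduce the benzylic cation (para-quinone methide) and give 3, where the route is rejoined; the carbinol stereocentre is destroyed in this reduction.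

**Further compounds**
F1 | step 4 | 3-[4-[3-methoxy-5-(9-oxononyl)phenoxy]-3,5-dimethoxyphenyl]propanal | O=CCCc1cc(OC)c(Oc2cc(OC)cc(CCCCCCCCC=O)c2)c(OC)c1
F0 | step 2 | none | none
F2 | step 1 | 4-(1-hydroxybut-3-en-1-yl)-2,6-dimethoxyphenol (racemic) | C=CCC(O)c1cc(OC)c(O)c(OC)c1
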